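## Structural features

The target is an 18-membered macrocyclic bis(bibenzyl) built from four six-membered rings: a 2-methoxy-1,4-benzoquinone (ring A), a para-phenylene (ring B), a 1,2,4-trisubstituted phenol (ring C) and a meta-phenylene (ring D). Ring A is numbered Q1 to Q6: Q1 and Q4 are the carbonyl carbons, Q2 carries the methoxy group, Q3 a hydrogen, Q5 the ether oxygen to ring D and Q6 a CH2CH2 bridge to ring B. Ring B is bound through its para oxygen to ring C, and ring C is joined to ring D by the second CH2CH2 bridge. There is no stereocentre, so every problem is one of connectivity, regiochemistry and ring closure. The fragile groups are the quinone and the free, electron-rich phenol of ring C. The quinone is reducible and is a vinylogous ester at Q2 and Q5, so alkoxides or amines can exchange the aryloxy group and open the macrocycle. The real difficulties are the closure of the 18-membered ring and the fully substituted ring A, whose four oxygen functions must be told apart. The key step uses the fact that the oxygen on ring B is bound to the ring C carbon ortho to the hydroxyl and meta to the side chain, the pattern left by oxidative coupling of two para-alkylphenols.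

## Logic of the disconnections

25 to 23: the two carbonyl groups of ring A are traced back to acetoxy groups. The quinone would not survive hydrogen, zinc or the thallium oxidant, whereas the diacetate is inert to all three. The forward step must free the hydroquinone with no nucleophilic base present once the quinone exists, and must oxidise it without touching the ring C phenol.

23 to 22: three aryl C–H bonds are exchanged for one C–Br and two C–Cl bonds. The halogens are control elements of the ring closure and carry no skeletal information, so they cost one step to remove. That step must cleave two hindered aryl chlorides while the phenyl esters stay.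

22 to 20 (key): the bond between the ring B oxygen and the ring C carbon ortho to the hydroxyl is cut, and a bromine returns to that carbon. This is the only ring-forming bond of the route; cutting it removes the macrocycle and leaves an open chain of four rings. The forward step must oxidise ring C and not ring B or ring A, join O to C and not C to C, and do so within one molecule.

20 to 19 to 17 to 16: the two benzylic ether bonds on rings B and C are restored, the diacetate is traced to the quinone, and the Q4–O bond is cut. Ring A then needs a single free hydroxyl at Q1 with an open para position. No hydroquinone protecting groups have to be carried or distinguished from those of rings B and C, which is the main change in precursor design. The forward steps need a para-selective phenol oxidation and an ether cleavage that spares phenyl acetates.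

16 to 15 to 12 + 14: both CH2CH2 bridges are taken back to C=C, and the ring D to ring C bridge is cut across its double bond. One reduction serves both bridges, but it must leave four aryl–halogen bonds and two benzylic ethers alone.

12 to 10 to 9 to 6 + 8: the phosphonium carbon of ring D is traced to an ester carbon, and the ring A to ring B bridge is cut across its double bond. The ester keeps the ring D carbon silent while the ring A carbon reacts, so the two different halogenated aldehydes can be introduced one after the other. The ylide of 6 must olefinate although it carries a phenoxide.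

6 to 5 to 4 to 3: C–P is traced to C–OH and then to the aldehyde, and the Q1 hydroxyl to a methyl ether. The formyl group activates the neighbouring bromide, directs the demethylation to Q1 and becomes the bridge carbon.

3 to 1 + 2: the ring A to ring D ether bond is cut between oxygen and Q5. Both pieces are simple and no halogenated ring is yet present to compete in the copper-catalysed coupling.

8 to 7 and 14 to 13: the benzylic ether bonds are cut. A group is needed that survives base, hydride, diimide, oxidation and zinc, and leaves under acid that does not touch acetates.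

## Other disconnections considered

Alternative 1: The cut removes two bonds of ring A at once, Q5–O and Q6–C(bridge). Ring A comes from the silyl triflate A1 and the rest from the arylacetic acid A2, which already holds rings B, C and D. In the forward step fluoride would strip the silyl and triflate groups from A1, and the strained triple bond so formed would insert into the carboxyl C–O bond of A2 to give the ortho-hydroxyaryl ketone A3.
- In its favour: two bonds form in one convergent step, and the benzyloxy group should steer the oxygen to Q5. The B–O–C ether is made earlier by an ordinary intermolecular etherification with fixed regiochemistry, and no thallium is used. On toxicity and on certainty of the ether position it is the better plan.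
- Against it here: A3 is open-chain, so the macrocycle still has to be closed, by copper-mediated etherification of a doubly ortho-substituted phenol with the ring D bromide. The ketone must be deoxygenated, the Q4 oxygen introduced and two protecting groups removed. The insertion also competes with simple O-arylation of the acid.
- Comparison: the ring A endgame is equal, since both plans oxidise a Q1 phenol at Q4. Mechanistically the alternative relies on polar aryne capture rather than on an oxidation-potential difference. In step economy it should be no shorter, because the hardest operation, the ring closure, is only postponed.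

Alternative 2: The cut is the Q1–Q2 bond, so ring A is the last ring made, inside a macrocycle that already exists. Heating the macrocyclic 4-ethynyl-4-hydroxycyclobutenone A4 would open the four-membered ring to a vinylketene, whose ketene carbon bonds to the alkyne terminus and gives the quinone A5.
- In its favour: the quinone oxidation level is delivered directly under neutral thermal conditions. Ring A needs no protecting groups and no late oxidation; on redox economy it is the better plan.
- Against it here: a macrocycle containing a strained, aryloxy-substituted cyclobutenone has to be assembled first, so a macrocyclisation and both diaryl ethers are still required and become harder. A5 also lacks the Q2 methoxy group, which needs an oxidative addition of methanol. That addition should favour Q2, the position beta to the more ketone-like Q4 carbonyl, but it exposes the aryloxy quinone to an alcohol nucleophile.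
- Comparison: structurally it solves ring A and nothing else. Mechanistically it is a pericyclic cascade against an ionic oxidation. In step count the saving on ring A would be used up by the squarate chemistry and the extra methoxylation.

Alternative 3: The cuts are the C3–C4 and C1–C2 bonds of ring C, which is grown from the aldehyde A6 and the aryloxymethyl vinyl ketone A7. Pyrrolidine would convert A6 into an enamine that adds to A7, and aldol condensation would close the cyclohexenone A8, racemic at the carbon that carries the bridge.
- In its favour: the ortho relation of ether oxygen and future hydroxyl on ring C is fixed by construction, so no ring selectivity is needed. The conditions are mild and metal-free. The iodide and vinyl groups of A8 prepare a palladium-catalysed ring closure. On regiochemical certainty it is the better plan.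
- Against it here: ring C is an ordinary benzene ring and building it from acyclic pieces is wasteful. A8 must be dehydrogenated to the phenol, and a stereocentre is created only to be destroyed. The macrocycle is still open and its closure would give a stilbene that needs reduction next to benzyl ethers. A7 is prone to polymerise and the aldehyde to self-condense.
- Comparison: both plans must hydrogenate and unmask at the end, so they are equal there. The alternative avoids thallium and halogen control elements. It should be clearly longer, because ring construction, aromatisation and ring closure are three separate operations, where the chosen plan needs one.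

Key step: step 15

Assumptions and remarks on the chemistry:
- Compounds 1, 2, 7 and 13 are taken as commercial.
- The stilbene double bonds of 9 to 12 and 15 are carried as E/Z mixtures, so their SMILES leave the geometry open.
- In step 15 the ring B oxygen is taken to attack the ortho carbon of the oxidised ring C directly, ipso to bromine. A conjugate addition to a para-methoxy dienone would place the oxygen meta to the carbonyl carbon and cannot give the ortho ether.

## Route

Step 1
Reactants: 1 6-bromo-2,3-dimethoxybenzaldehyde; 2 methyl 3-hydroxybenzoate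
Product: 3 methyl 3-(2-formyl-3,4-dimethoxyphenoxy)benzoate
Conditions: CuI (copper iodide, monovalent copper, 10 mol %), N,N-dimethylglycine hydrochloride, Cs2CO3, 1,4-dioxane, 90 °C
Reagents that add atoms: none
Why: Ullmann-type copper-catalysed O-arylation of a phenol; the formyl group ortho to bromine activates the halide, and neither partner has enolisable protons, so aldehyde and ester should survive the carbonate base.

Step 2
Reactants: 3 methyl 3-(2-formyl-3,4-dimethoxyphenoxy)benzoate
Product: 4 methyl 3-(2-formyl-3-hydroxy-4-methoxyphenoxy)benzoate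
Conditions: BCl3 (2 equiv), CH2Cl2, −78 °C to 0 °C; aqueous NaHCO3
Reagents that add atoms: none
Why: Chelation-controlled Lewis acid demethylation: boron bridges the formyl oxygen and the neighbouring methoxy oxygen, and chloride removes that methyl group only. The second methoxy group, the diaryl ether and, at low temperature, the methyl ester should remain.

Step 3
Reactants: 4 methyl 3-(2-formyl-3-hydroxy-4-methoxyphenoxy)benzoate
Product: 5 methyl 3-[3-hydroxy-2-(hydroxymethyl)-4-methoxyphenoxy]benzoate
Conditions: NaBH4, MeOH–THF, 0 °C
Reagents that add atoms: none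
Why: Chemoselective borohydride reduction of an aldehyde in the presence of an aryl ester.

Step 4
Reactants: 5 methyl 3-[3-hydroxy-2-(hydroxymethyl)-4-methoxyphenoxy]benzoate
Product: 6 {2-hydroxy-3-methoxy-6-[3-(methoxycarbonyl)phenoxy]benzyl}triphenylphosphonium bromide
Conditions: PPh3·HBr, MeCN, reflux
Reagents that add atoms: triphenylphosphine hydrobromide, c1ccc(cc1)[PH+](c1ccccc1)c1ccccc1.[Br-]
Why: Acid-promoted substitution of an ortho-hydroxybenzylic alcohol by PPh3, the usual entry to (2-hydroxybenzyl)phosphonium salts. The activated benzylic position ionises readily and the ester is inert to anhydrous HBr.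

Step 5
Reactants: 7 3,5-dichloro-4-hydroxybenzaldehyde
Product: 8 3,5-dichloro-4-[(4-methoxybenzyl)oxy]benzaldehyde
Conditions: 4-MeOC6H4CH2Cl, K2CO3, Bu4NI (cat.), DMF, 60 °C
Reagents that add atoms: 4-methoxybenzyl chloride, COc1ccc(CCl)cc1
Why: Williamson ether synthesis; carbonate fully deprotonates the acidic dihalophenol and iodide catalysis compensates for the low nucleophilicity of its phenoxide.

Step 6
Reactants: 6 {2-hydroxy-3-methoxy-6-[3-(methoxycarbonyl)phenoxy]benzyl}triphenylphosphonium bromide; 8 3,5-dichloro-4-[(4-methoxybenzyl)oxy]benzaldehyde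
Product: 9 methyl 3-[2-(2-{3,5-dichloro-4-[(4-methoxybenzyl)oxy]phenyl}ethenyl)-3-hydroxy-4-methoxyphenoxy]benzoate (E/Z mixture)
Conditions: LiN(SiMe3)2 (2.2 equiv), THF, −78 °C to rt
Reagents that add atoms: none
Why: Wittig olefination: the first equivalent of base forms the phenoxide and the second the semi-stabilised ylide, which adds to the electron-poor aldehyde. The E/Z ratio does not matter because the double bond is saturated in step 11.

Step 7
Reactants: 9 methyl 3-[2-(2-{3,5-dichloro-4-[(4-methoxybenzyl)oxy]phenyl}ethenyl)-3-hydroxy-4-methoxyphenoxy]benzoate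
Product: 10 2-(2-{3,5-dichloro-4-[(4-methoxybenzyl)oxy]phenyl}ethenyl)-3-[3-(hydroxymethyl)phenoxy]-6-methoxyphenol
Conditions: iBu2AlH (3.5 equiv), CH2Cl2, −78 °C to 0 °C; aqueous potassium sodium tartrate
Reagents that add atoms: none
Why: Hydride reduction of the benzoate ester to the benzylic alcohol; the phenol consumes one equivalent, and aryl chlorides, the alkene and the benzylic ether are inert at low temperature.

Step 8
Reactants: 10 2-(2-{3,5-dichloro-4-[(4-methoxybenzyl)oxy]phenyl}ethenyl)-3-[3-(hydroxymethyl)phenoxy]-6-methoxyphenol
Product: 12 {3-[2-(2-{3,5-dichloro-4-[(4-methoxybenzyl)oxy]phenyl}ethenyl)-3-hydroxy-4-methoxyphenoxy]benzyl}triphenylphosphonium bromide, via benzylic bromide 11 (not isolated)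
Conditions: CBr4, PPh3, CH2Cl2, 0 °C; then PPh3, MeCN, 70 °C
Reagents that add atoms: triphenylphosphine, c1ccc(cc1)P(c1ccccc1)c1ccccc1; carbon tetrabromide (source of the bromide counter-ion), BrC(Br)(Br)Br
Why: Appel bromination of the primary benzylic alcohol under neutral conditions, which spare the acid-labile 4-methoxybenzyl ether, followed by SN2 quaternisation of PPh3 by the benzylic bromide.

Step 9
Reactants: 13 3,5-dibromo-4-hydroxybenzaldehyde
Product: 14 3,5-dibromo-4-[(4-methoxybenzyl)oxy]benzaldehyde
Conditions: 4-MeOC6H4CH2Cl, K2CO3, Bu4NI (cat.), DMF, 60 °C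
Reagents that add atoms: 4-methoxybenzyl chloride, COc1ccc(CCl)cc1
Why: Williamson ether synthesis, as in step 5.

Step 10
Reactants: 12 {3-[2-(2-{3,5-dichloro-4-[(4-methoxybenzyl)oxy]phenyl}ethenyl)-3-hydroxy-4-methoxyphenoxy]benzyl}triphenylphosphonium bromide; 14 3,5-dibromo-4-[(4-methoxybenzyl)oxy]benzaldehyde
Product: 15 3-[3-(2-{3,5-dibromo-4-[(4-methoxybenzyl)oxy]phenyl}ethenyl)phenoxy]-2-(2-{3,5-dichloro-4-[(4-methoxybenzyl)oxy]phenyl}ethenyl)-6-methoxyphenol (mixture of alkene isomers)
Conditions: LiN(SiMe3)2 (2.2 equiv), THF, −78 °C to rt
Reagents that add atoms: none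
Why: Second Wittig olefination under the conditions of step 6; aryl bromides and chlorides should not react with the hindered amide base at low temperature.

Step 11
Reactants: 15 3-[3-(2-{3,5-dibromo-4-[(4-methoxybenzyl)oxy]phenyl}ethenyl)phenoxy]-2-(2-{3,5-dichloro-4-[(4-methoxybenzyl)oxy]phenyl}ethenyl)-6-methoxyphenol
Product: 16 3-[3-(2-{3,5-dibromo-4-[(4-methoxybenzyl)oxy]phenyl}ethyl)phenoxy]-2-(2-{3,5-dichloro-4-[(4-methoxybenzyl)oxy]phenyl}ethyl)-6-methoxyphenol
Conditions: TsNHNH2 (large excess, in portions), NaOAc, DME–H2O, reflux
Reagents that add atoms: none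
Why: Diimide reduction: diimide from the sulfonyl hydrazide transfers two hydrogens to each C=C through a cyclic transition state. No metal surface or hydride is involved, so the C–Br, C–Cl and benzylic C–O bonds should remain.

Step 12
Reactants: 16 3-[3-(2-{3,5-dibromo-4-[(4-methoxybenzyl)oxy]phenyl}ethyl)phenoxy]-2-(2-{3,5-dichloro-4-[(4-methoxybenzyl)oxy]phenyl}ethyl)-6-methoxyphenol
Product: 17 2-[3-(2-{3,5-dibromo-4-[(4-methoxybenzyl)oxy]phenyl}ethyl)phenoxy]-3-(2-{3,5-dichloro-4-[(4-methoxybenzyl)oxy]phenyl}ethyl)-5-methoxy-1,4-benzoquinone
Conditions: ON(SO3K)2 (2.5 equiv), KH2PO4, Bu4NHSO4 (cat.), CH2Cl2–H2O, rt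
Reagents that add atoms: potassium nitrosodisulfonate (supplies the Q4 oxygen), [K+].[K+].[O]N(S(=O)(=O)[O-])S(=O)(=O)[O-]
Why: Teuber oxidation: the nitrosodisulfonate radical abstracts the phenolic hydrogen and a second radical combines at the free para carbon Q4, which collapses to the para-quinone. Both ortho positions are substituted, and rings B and C are ethers, not phenols, so they should stay untouched.

Step 13
Reactants: 17 2-[3-(2-{3,5-dibromo-4-[(4-methoxybenzyl)oxy]phenyl}ethyl)phenoxy]-3-(2-{3,5-dichloro-4-[(4-methoxybenzyl)oxy]phenyl}ethyl)-5-methoxy-1,4-benzoquinone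
Product: 19 2-[3-(2-{3,5-dibromo-4-[(4-methoxybenzyl)oxy]phenyl}ethyl)phenoxy]-3-(2-{3,5-dichloro-4-[(4-methoxybenzyl)oxy]phenyl}ethyl)-5-methoxy-1,4-phenylene diacetate, via hydroquinone 18 (not isolated)
Conditions: Zn dust, Ac2O, pyridine, DMAP (cat.), rt to 50 °C
Reagents that add atoms: acetic anhydride, CC(=O)OC(C)=O
Why: Reductive acetylation: zinc reduces the quinone and the hydroquinone is acylated as it forms, so the air-sensitive diol is never handled. Zinc dust under these conditions should not insert into aryl bromides.

Step 14
Reactants: 19 2-[3-(2-{3,5-dibromo-4-[(4-methoxybenzyl)oxy]phenyl}ethyl)phenoxy]-3-(2-{3,5-dichloro-4-[(4-methoxybenzyl)oxy]phenyl}ethyl)-5-methoxy-1,4-phenylene diacetate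
Product: 20 2-{3-[2-(3,5-dibromo-4-hydroxyphenyl)ethyl]phenoxy}-3-[2-(3,5-dichloro-4-hydroxyphenyl)ethyl]-5-methoxy-1,4-phenylene diacetate (seco bis-phenol)
Conditions: CF3CO2H, Et3SiH, CH2Cl2, 0 °C
Reagents that add atoms: none
Why: Acidolysis of 4-methoxybenzyl aryl ethers through the stabilised benzylic cation, which the silane reduces before it can alkylate the freed phenols. Aryl acetates, the aryl methyl ether and the diaryl ether are stable to anhydrous acid at 0 °C.

Step 15
Reactants: 20 2-{3-[2-(3,5-dibromo-4-hydroxyphenyl)ethyl]phenoxy}-3-[2-(3,5-dichloro-4-hydroxyphenyl)ethyl]-5-methoxy-1,4-phenylene diacetate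
Product: 22 macrocyclic diaryl ether bearing the free ring C hydroxyl ortho to the new ether (ring C monobromo; ring B dichloro; ring A diacetate), via bromodienone 21 (not isolated)
Conditions: Tl(NO3)3·3H2O (2.5 equiv), MeOH–THF, high dilution, −20 °C to rt; then Zn dust, AcOH, rt
Reagents that add atoms: none
Why: Phenol exchange on Tl(NO3)3 gives an aryloxythallium species of ring C, and two-electron transfer (trivalent to monovalent thallium) leaves a phenoxonium ion with positive charge on the two bromine-bearing ortho carbons and the alkylated para carbon. The ring B hydroxyl captures one ortho carbon ipso to bromine and gives bromodienone 21; capture of the cation by methanol at the para carbon is reversible in the acidic medium and feeds the same path. Zinc in acetic acid then transfers two electrons to 21, bromide leaves from the carbon alpha to the carbonyl group, and the resulting dienolate is the aromatic phenoxide of 22, so the hydroxyl ends up free and ortho to the new ether. The closest known reaction type is the Tl(NO3)3 oxidation of ortho,ortho'-dihalophenols to open-chain and macrocyclic diaryl ethers followed by zinc reduction. The 18-membered ring closes by intramolecular attack of an oxygen nucleophile on a cationic sp2 carbon, an end-to-end macrocyclisation that needs high dilution and is not restricted by ring-size rules. No stereocentre is set: the sp3 carbon of 21 forms as a racemate and is flattened again on reduction. Three selectivities are needed: oxidation of ring C and not ring B (the dibromophenol has the lower oxidation potential, the dichlorophenol remains the nucleophile, and ring A is switched off by its two acetates); O–C and not C–C coupling (every ortho position carries a halogen and both para positions carry the bridges); and ortho instead of para attack (an adduct at the quaternary para carbon can only revert).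

Step 16
Reactants: 22 macrocyclic diaryl ether (ring C monobromo; ring B dichloro; ring A diacetate)
Product: 23 halogen-free macrocyclic diaryl ether, ring A as diacetate, ring C as free phenol
Conditions: H2 (1–3 atm), 10% Pd/C, Et3N, EtOAc–THF, rt
Reagents that add atoms: none
Why: Catalytic hydrogenolysis of aryl–halogen bonds on palladium, with the amine taking up the hydrogen halides. The aprotic medium should keep the phenyl acetates intact, and the ring C phenol is unaffected.

Step 17
Reactants: 23 halogen-free macrocyclic diaryl ether diacetate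
Product: 25 CNP0332646.0 (macrocyclic 2-methoxy-5-aryloxy-6-alkyl-1,4-benzoquinone), via macrocyclic hydroquinone 24 (not isolated)
Conditions: HCl (from AcCl) in MeOH, 40 °C, argon; evaporate; then Ag2O, Na2SO4, acetone, rt
Reagents that add atoms: none
Why: Acid-catalysed transesterification frees the hydroquinone in the absence of oxygen and of any nucleophilic base. Ag2O then oxidises it under neutral conditions, so the aryloxy group of the quinone never meets an alkoxide and the isolated ring C phenol should not be attacked.

## Compound list

1 | 6-bromo-2,3-dimethoxybenzaldehyde | COc1ccc(Br)c(C=O)c1OC | starting material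
2 | methyl 3-hydroxybenzoate | COC(=O)c1cccc(O)c1 | starting material
3 | methyl 3-(2-formyl-3,4-dimethoxyphenoxy)benzoate | COC(=O)c1cccc(Oc2ccc(OC)c(OC)c2C=O)c1 | intermediate
4 | methyl 3-(2-formyl-3-hydroxy-4-methoxyphenoxy)benzoate | COC(=O)c1cccc(Oc2ccc(OC)c(O)c2C=O)c1 | intermediate
5 | methyl 3-[3-hydroxy-2-(hydroxymethyl)-4-methoxyphenoxy]benzoate | COC(=O)c1cccc(Oc2ccc(OC)c(O)c2CO)c1 | intermediate
6 | {2-hydroxy-3-methoxy-6-[3-(methoxycarbonyl)phenoxy]benzyl}triphenylphosphonium bromide | COC(=O)c1cccc(Oc2ccc(OC)c(O)c2C[P+](c2ccccc2)(c2ccccc2)c2ccccc2)c1.[Br-] | intermediate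
7 | 3,5-dichloro-4-hydroxybenzaldehyde | O=Cc1cc(Cl)c(O)c(Cl)c1 | starting material
8 | 3,5-dichloro-4-[(4-methoxybenzyl)oxy]benzaldehyde | O=Cc1cc(Cl)c(OCc2ccc(OC)cc2)c(Cl)c1 | intermediate
9 | methyl 3-[2-(2-{3,5-dichloro-4-[(4-methoxybenzyl)oxy]phenyl}ethenyl)-3-hydroxy-4-methoxyphenoxy]benzoate (E/Z mixture) | COC(=O)c1cccc(Oc2ccc(OC)c(O)c2C=Cc2cc(Cl)c(OCc3ccc(OC)cc3)c(Cl)c2)c1 | intermediate
10 | 2-(2-{3,5-dichloro-4-[(4-methoxybenzyl)oxy]phenyl}ethenyl)-3-[3-(hydroxymethyl)phenoxy]-6-methoxyphenol (E/Z mixture) | OCc1cccc(Oc2ccc(OC)c(O)c2C=Cc2cc(Cl)c(OCc3ccc(OC)cc3)c(Cl)c2)c1 | intermediate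
11 | 3-[3-(bromomethyl)phenoxy]-2-(2-{3,5-dichloro-4-[(4-methoxybenzyl)oxy]phenyl}ethenyl)-6-methoxyphenol (E/Z mixture) | BrCc1cccc(Oc2ccc(OC)c(O)c2C=Cc2cc(Cl)c(OCc3ccc(OC)cc3)c(Cl)c2)c1 | intermediate (not isolated)
12 | {3-[2-(2-{3,5-dichloro-4-[(4-methoxybenzyl)oxy]phenyl}ethenyl)-3-hydroxy-4-methoxyphenoxy]benzyl}triphenylphosphonium bromide (E/Z mixture) | COc1ccc(COc2c(Cl)cc(C=Cc3c(O)c(OC)ccc3Oc3cccc(C[P+](c4ccccc4)(c4ccccc4)c4ccccc4)c3)cc2Cl)cc1.[Br-] | intermediate
13 | 3,5-dibromo-4-hydroxybenzaldehyde | O=Cc1cc(Br)c(O)c(Br)c1 | starting material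
14 | 3,5-dibromo-4-[(4-methoxybenzyl)oxy]benzaldehyde | O=Cc1cc(Br)c(OCc2ccc(OC)cc2)c(Br)c1 | intermediate
15 | 3-[3-(2-{3,5-dibromo-4-[(4-methoxybenzyl)oxy]phenyl}ethenyl)phenoxy]-2-(2-{3,5-dichloro-4-[(4-methoxybenzyl)oxy]phenyl}ethenyl)-6-methoxyphenol (mixture of alkene isomers) | COc1ccc(COc2c(Cl)cc(C=Cc3c(O)c(OC)ccc3Oc3cccc(C=Cc4cc(Br)c(OCc5ccc(OC)cc5)c(Br)c4)c3)cc2Cl)cc1 | intermediate
16 | 3-[3-(2-{3,5-dibromo-4-[(4-methoxybenzyl)oxy]phenyl}ethyl)phenoxy]-2-(2-{3,5-dichloro-4-[(4-methoxybenzyl)oxy]phenyl}ethyl)-6-methoxyphenol | COc1ccc(COc2c(Cl)cc(CCc3c(O)c(OC)ccc3Oc3cccc(CCc4cc(Br)c(OCc5ccc(OC)cc5)c(Br)c4)c3)cc2Cl)cc1 | intermediate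
17 | 2-[3-(2-{3,5-dibromo-4-[(4-methoxybenzyl)oxy]phenyl}ethyl)phenoxy]-3-(2-{3,5-dichloro-4-[(4-methoxybenzyl)oxy]phenyl}ethyl)-5-methoxy-1,4-benzoquinone | COC1=CC(=O)C(Oc2cccc(CCc3cc(Br)c(OCc4ccc(OC)cc4)c(Br)c3)c2)=C(CCc2cc(Cl)c(OCc3ccc(OC)cc3)c(Cl)c2)C1=O | intermediate
18 | 2-[3-(2-{3,5-dibromo-4-[(4-methoxybenzyl)oxy]phenyl}ethyl)phenoxy]-3-(2-{3,5-dichloro-4-[(4-methoxybenzyl)oxy]phenyl}ethyl)-5-methoxybenzene-1,4-diol | COc1cc(O)c(Oc2cccc(CCc3cc(Br)c(OCc4ccc(OC)cc4)c(Br)c3)c2)c(CCc2cc(Cl)c(OCc3ccc(OC)cc3)c(Cl)c2)c1O | intermediate (not isolated)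
19 | 2-[3-(2-{3,5-dibromo-4-[(4-methoxybenzyl)oxy]phenyl}ethyl)phenoxy]-3-(2-{3,5-dichloro-4-[(4-methoxybenzyl)oxy]phenyl}ethyl)-5-methoxy-1,4-phenylene diacetate | COc1cc(OC(C)=O)c(Oc2cccc(CCc3cc(Br)c(OCc4ccc(OC)cc4)c(Br)c3)c2)c(CCc2cc(Cl)c(OCc3ccc(OC)cc3)c(Cl)c2)c1OC(C)=O | intermediate
20 | 2-{3-[2-(3,5-dibromo-4-hydroxyphenyl)ethyl]phenoxy}-3-[2-(3,5-dichloro-4-hydroxyphenyl)ethyl]-5-methoxy-1,4-phenylene diacetate (seco bis-phenol) | COc1cc(OC(C)=O)c(Oc2cccc(CCc3cc(Br)c(O)c(Br)c3)c2)c(CCc2cc(Cl)c(O)c(Cl)c2)c1OC(C)=O | intermediate
21 | macrocyclic 6-aryloxy-2,6-dibromocyclohexa-2,4-dienone (ring C oxidised; the ring B oxygen and one bromine on the same sp3 carbon; racemic) | COc1cc(OC(C)=O)c2c(CCc3cc(Cl)c(c(Cl)c3)OC3(Br)C=C(C=C(Br)C3=O)CCc3cccc(c3)O2)c1OC(C)=O | intermediate (not isolated)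
22 | macrocyclic diaryl ether: ring C 2-aryloxy-6-bromophenol, ring B 2,6-dichloro, ring A diacetate | COc1cc(OC(C)=O)c2c(CCc3cc(Cl)c(c(Cl)c3)Oc3cc(cc(Br)c3O)CCc3cccc(c3)O2)c1OC(C)=O | intermediate
23 | halogen-free macrocyclic diaryl ether: ring A hydroquinone diacetate, ring C free phenol | COc1cc(OC(C)=O)c2c(CCc3ccc(cc3)Oc3cc(ccc3O)CCc3cccc(c3)O2)c1OC(C)=O | intermediate
24 | macrocyclic hydroquinone (ring A benzene-1,4-diol, ring C phenol) | COc1cc(O)c2c(CCc3ccc(cc3)Oc3cc(ccc3O)CCc3cccc(c3)O2)c1O | intermediate (not isolated)
25 | CNP0332646.0, macrocyclic 2-methoxy-5-aryloxy-6-alkyl-1,4-benzoquinone | COC1=CC(=O)C2=C(CCc3ccc(cc3)Oc3cc(ccc3O)CCc3cccc(c3)O2)C1=O | target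

## Step count and least certain steps

Total: 17 steps. Longest linear sequence: 15 steps (steps 1 to 4, 6 to 8 and 10 to 17, from 1 to 25); steps 5 and 9 are side branches.

Step 15 (key step). Most likely to go wrong: intermolecular coupling and over-oxidation may outrun the entropically costly 18-membered closure. Ring selectivity may also erode through oxidation of ring B, because the two halophenols differ only moderately in oxidation potential. The fallback sets out from 6 and returns at 24. It makes the ring B to ring C ether first, intermolecularly, and closes the macrocycle by a Wittig reaction.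
- Purchased 4-(benzyloxy)-3-hydroxybenzaldehyde F1 is converted with ethylene glycol and TsOH into 2-(benzyloxy)-5-(1,3-dioxolan-2-yl)phenol F2.
- Nucleophilic aromatic substitution on 4-fluorobenzaldehyde (K2CO3, DMF, 120 °C) gives 4-[2-(benzyloxy)-5-(1,3-dioxolan-2-yl)phenoxy]benzaldehyde F3.
- Wittig reaction with the ylide of 6 gives the stilbene ester F4, and iBu2AlH gives the benzylic alcohol F5.
- Appel bromination, quaternisation with PPh3 and aqueous HCl give the formyl phosphonium salt F6.
- K2CO3 and 18-crown-6 in CH2Cl2 at high dilution close the ring to the macrocyclic bis-stilbene F7.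
- ON(SO3K)2 oxidises the ring A phenol to the macrocyclic quinone F8.
- Hydrogenation over Pd/C saturates both double bonds, removes the benzyl group and reduces the quinone to 24, which is oxidised with Ag2O as in step 17.

Step 6. Most likely to go wrong: the phenoxide–phosphonium zwitterion formed from 6 may lose PPh3 and oligomerise before the ylide meets the aldehyde. The fallback sets out from 8 and 4, returns at 9, and reverses the roles of the partners. NaBH4 reduces 8 to 3,5-dichloro-4-[(4-methoxybenzyl)oxy]benzyl alcohol F9. CBr4/PPh3 followed by more PPh3 gives {3,5-dichloro-4-[(4-methoxybenzyl)oxy]benzyl}triphenylphosphonium bromide F10. Its ylide (LiN(SiMe3)2, with one extra equivalent for the phenol) is condensed with aldehyde 4 to give 9 directly, which makes steps 3 and 4 unnecessary.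

Step 11. Most likely to go wrong: incomplete hydrogen transfer to the double bond next to ring A, which is flanked by two ortho substituents and is electron-rich, while diimide disproportionates. The fallback sets out from 15 and returns at 16. It replaces transfer reduction by catalytic hydrogenation over sulfided platinum on carbon under H2 pressure, a catalyst that saturates alkenes while sparing aryl bromides, aryl chlorides and benzylic ethers. This fallback makes no new compound (F0).

Step 17. Most likely to go wrong: slow solvolysis of the hindered Q1 acetate, which invites forcing conditions, followed by exchange of the aryloxy group or oxidation of the ring C phenol once the quinone is present. The fallback sets out from 23 and returns at 25. The esters are cleaved reductively instead of by solvolysis (LiAlH4, THF, 0 °C, acidic quench under argon), which reaches 24 with no acyl-transfer equilibrium and no alcohol nucleophile. Oxidation with Ag2O follows as before. This fallback makes no new compound (F0).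

## Further compounds

F1 | step 15 | 4-(benzyloxy)-3-hydroxybenzaldehyde (purchased) | O=Cc1ccc(OCc2ccccc2)c(O)c1
F2 | step 15 | 2-(benzyloxy)-5-(1,3-dioxolan-2-yl)phenol | Oc1cc(C2OCCO2)ccc1OCc1ccccc1
F3 | step 15 | 4-[2-(benzyloxy)-5-(1,3-dioxolan-2-yl)phenoxy]benzaldehyde | O=Cc1ccc(Oc2cc(C3OCCO3)ccc2OCc2ccccc2)cc1
F4 | step 15 | methyl 3-{2-[2-(4-{2-(benzyloxy)-5-(1,3-dioxolan-2-yl)phenoxy}phenyl)ethenyl]-3-hydroxy-4-methoxyphenoxy}benzoate (E/Z mixture) | COC(=O)c1cccc(Oc2ccc(OC)c(O)c2C=Cc2ccc(Oc3cc(C4OCCO4)ccc3OCc3ccccc3)cc2)c1
F5 | step 15 | 2-[2-(4-{2-(benzyloxy)-5-(1,3-dioxolan-2-yl)phenoxy}phenyl)ethenyl]-3-[3-(hydroxymethyl)phenoxy]-6-methoxyphenol (E/Z mixture) | OCc1cccc(Oc2ccc(OC)c(O)c2C=Cc2ccc(Oc3cc(C4OCCO4)ccc3OCc3ccccc3)cc2)c1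
F6 | step 15 | {3-[2-(2-{4-[2-(benzyloxy)-5-formylphenoxy]phenyl}ethenyl)-3-hydroxy-4-methoxyphenoxy]benzyl}triphenylphosphonium bromide (E/Z mixture) | O=Cc1ccc(OCc2ccccc2)c(Oc2ccc(C=Cc3c(O)c(OC)ccc3Oc3cccc(C[P+](c4ccccc4)(c4ccccc4)c4ccccc4)c3)cc2)c1.[Br-]
F7 | step 15 | macrocyclic bis-stilbene: ring A 2-methoxyphenol, ring C benzyl ether (mixture of alkene isomers) | COc1ccc2c(C=Cc3ccc(cc3)Oc3cc(ccc3OCc3ccccc3)C=Cc3cccc(c3)O2)c1O
F8 | step 15 | macrocyclic bis-stilbene quinone: ring A 2-methoxy-1,4-benzoquinone, ring C benzyl ether (mixture of alkene isomers) | COC1=CC(=O)C2=C(C=Cc3ccc(cc3)Oc3cc(ccc3OCc3ccccc3)C=Cc3cccc(c3)O2)C1=O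
F9 | step 6 | 3,5-dichloro-4-[(4-methoxybenzyl)oxy]benzyl alcohol | OCc1cc(Cl)c(OCc2ccc(OC)cc2)c(Cl)c1
F10 | step 6 | {3,5-dichloro-4-[(4-methoxybenzyl)oxy]benzyl}triphenylphosphonium bromide | COc1ccc(COc2c(Cl)cc(C[P+](c3ccccc3)(c3ccccc3)c3ccccc3)cc2Cl)cc1.[Br-]
F0 | step 11 | none | none
F0 | step 17 | none | none
A1 | alternative 1 | 2-(benzyloxy)-3-methoxy-6-(trimethylsilyl)phenyl trifluoromethanesulfonate | COc1ccc([Si](C)(C)C)c(OS(=O)(=O)C(F)(F)F)c1OCc1ccccc1
A2 | alternative 1 | (4-{5-[2-(3-bromophenyl)ethyl]-2-(methoxymethoxy)phenoxy}phenyl)acetic acid | OC(=O)Cc1ccc(cc1)Oc1cc(ccc1OCOC)CCc1cccc(Br)c1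
A3 | alternative 1 | 1-[2-(benzyloxy)-6-hydroxy-3-methoxyphenyl]-2-(4-{5-[2-(3-bromophenyl)ethyl]-2-(methoxymethoxy)phenoxy}phenyl)ethanone | COc1ccc(O)c(C(=O)Cc2ccc(cc2)Oc2cc(ccc2OCOC)CCc2cccc(Br)c2)c1OCc1ccccc1
A4 | alternative 2 | macrocyclic 4-ethynyl-4-hydroxycyclobut-2-enone: C2 bears the bridge to ring B, C3 the oxygen to ring D, ring C as methoxymethyl ether (racemic) | C#CC1(O)C(=O)C2=C1Oc1cccc(CCc3ccc(OCOC)c(c3)Oc3ccc(CC2)cc3)c1
A5 | alternative 2 | macrocyclic 2-aryloxy-3-alkyl-1,4-benzoquinone without the Q2 methoxy group, ring C as methoxymethyl ether | O=C1C=CC(=O)C2=C1CCc1ccc(cc1)Oc1cc(ccc1OCOC)CCc1cccc(c1)O2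
A6 | alternative 3 | 4-{3-[2,5-bis(benzyloxy)-6-ethenyl-3-methoxyphenoxy]phenyl}butanal | O=CCCCc1cccc(Oc2c(OCc3ccccc3)cc(OC)c(OCc3ccccc3)c2C=C)c1
A7 | alternative 3 | 1-(4-iodophenoxy)but-3-en-2-one | C=CC(=O)COc1ccc(I)cc1
A8 | alternative 3 | 2-(4-iodophenoxy)-4-(2-{3-[2,5-bis(benzyloxy)-6-ethenyl-3-methoxyphenoxy]phenyl}ethyl)cyclohex-2-enone (racemic) | O=C1CCC(CCc2cccc(Oc3c(OCc4ccccc4)cc(OC)c(OCc4ccccc4)c3C=C)c2)C=C1Oc1ccc(I)cc1
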